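**Retrosynthetic overview**
1. Iridal ⇒ bis-silyl (Z)-allylic alcohol. The tetrasubstituted C2=C7 alkene is not made by olefinating a hindered ketone; it comes from chromium-mediated cis-1,4-addition of H2 to an s-cis 2-(hydroxymethyl)-1,3-diene (Stille coupling of a C7 enol triflate), so the diene dictates the geometry.
2. C7 carbonyl, C6 stereocentre and C13–C14 bond ⇒ one cyclic hydroboration / B-alkyl Suzuki / oxidation of a 1,4-diene, in which the C11 vinyl group carries boron across one ring face and delivers H to C6.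
3. C10 carbinol / C11 quaternary pair ⇒ semipinacol 1,2-vinyl shift of a cis-2,3-epoxy tertiary alcohol; absolute configuration from one CBS reduction of 2,3-dimethylcyclohexenone.
4. Side chain ⇒ (E)-alkenyl iodide from geranylacetone (ketone-to-alkyne, Zr-catalysed carboalumination/iodination).
5. Ring order: the only carbocycle is bought with the starting enone; no ring-forming step, no bicyclic (Wieland–Miescher-type) precursor and no ring cleavage.

Assumption: iridal locants are used (C1 = CHO carbon, C2 = its alkene carbon, C3 = CH2OH carbon, C6/C7/C10/C11 = ring carbons bearing the hydroxypropyl group, the exocyclic alkene, the tertiary OH and the quaternary centre, C12/C13 = first two side-chain carbons); the target read from the SMILES is (2Z,6R,10S,11S).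

**Route**

Step 1
Reactants: 1 2,3-dimethylcyclohex-2-en-1-one
Product: 2 (R)-2,3-dimethylcyclohex-2-en-1-ol
Conditions: (S)-Me-CBS oxazaborolidine (10 mol %), BH3·SMe2, THF, −20 °C; MeOH, aq. work-up
Reagents that add atoms: none
Why: Corey–Bakshi–Shibata reduction in which the methyl-substituted alkene carbon is the large group, so the (S)-catalyst gives the (R)-carbinol that relays absolute configuration to all later centres.

Step 2
Reactants: 2 (R)-2,3-dimethylcyclohex-2-en-1-ol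
Product: 3 (1R,2R,6S)-1,6-dimethyl-7-oxabicyclo[4.1.0]heptan-2-ol (epoxide syn to OH)
Conditions: VO(acac)2 (2 mol %), t-BuOOH (decane), CH2Cl2, 0 °C → rt
Reagents that add atoms: tert-butyl hydroperoxide CC(C)(C)OO
Why: Vanadium-catalysed hydroxyl-directed epoxidation delivers oxygen to the alkene face syn to the carbinol, fixing the future C10–O configuration.

Step 3
Reactants: 3 (1R,2R,6S)-1,6-dimethyl-7-oxabicyclo[4.1.0]heptan-2-ol
Product: 4 (1S,6S)-1,6-dimethyl-7-oxabicyclo[4.1.0]heptan-2-one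
Conditions: (n-Pr4N)RuO4 (5 mol %), NMO, 4 Å MS, CH2Cl2, rt
Reagents that add atoms: none
Why: Ley–Griffith oxidation is neutral, so the acid-sensitive tetrasubstituted epoxide and its two stereocentres are untouched.

Step 4
Reactants: 4 (1S,6S)-1,6-dimethyl-7-oxabicyclo[4.1.0]heptan-2-one
Product: 5 (1R,2S,6S)-2-ethenyl-1,6-dimethyl-7-oxabicyclo[4.1.0]heptan-2-ol (OH syn to epoxide, vinyl anti)
Conditions: CH2=CHMgBr, CeCl3, THF, −78 °C; aq. work-up
Reagents that add atoms: vinylmagnesium bromide C=C[Mg]Br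
Why: Organocerium-modified Grignard 1,2-addition occurs on the carbonyl face anti to the epoxide oxygen, placing the vinyl group antiperiplanar to the C11–O bond.

Step 5
Reactants: 5 (1R,2S,6S)-2-ethenyl-1,6-dimethyl-7-oxabicyclo[4.1.0]heptan-2-ol
Product: 7 (2R,3S)-2-ethenyl-2,3-dimethyl-3-(triethylsilyloxy)cyclohexan-1-one, via hydroxy ketone 6 (not isolated)
Conditions: BF3·OEt2 (1.0 equiv), CH2Cl2, −78 °C; then 2,6-lutidine, Et3SiOTf, −78 → 0 °C
Reagents that add atoms: triethylsilyl triflate CC[Si](CC)(CC)OS(=O)(=O)C(F)(F)F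
Why: Semipinacol rearrangement of a 2,3-epoxy alcohol in which the antiperiplanar vinyl group shifts to C11 with inversion as the C11–O bond breaks, creating the quaternary centre trans to the retained C10 oxygen, which is then silylated in the same flask.

Step 6
Reactants: 7 (2R,3S)-2-ethenyl-2,3-dimethyl-3-(triethylsilyloxy)cyclohexan-1-one
Product: 8 (5S,6R)-6-ethenyl-5,6-dimethyl-5-(triethylsilyloxy)cyclohex-1-en-1-yl trifluoromethanesulfonate
Conditions: KN(SiMe3)2, THF, −78 °C; PhNTf2, −78 → 0 °C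
Reagents that add atoms: N-phenyl-bis(trifluoromethanesulfonimide) O=S(=O)(N(c1ccccc1)S(=O)(=O)C(F)(F)F)C(F)(F)F
Why: The ketone has a single enolisable position (C7) because C11 is quaternary, so enolate O-triflation is regiospecific and the silylated carbinol cannot undergo retro-aldol cleavage.

Step 7
Reactants: 8 (5S,6R)-6-ethenyl-5,6-dimethyl-5-(triethylsilyloxy)cyclohex-1-en-1-yl trifluoromethanesulfonate; 9 allyl tert-butyldimethylsilyl ether
Product: 11 tert-butyl-[3-[(5S,6S)-6-ethenyl-5,6-dimethyl-5-(triethylsilyloxy)cyclohex-1-en-1-yl]propoxy]dimethylsilane, via alkylborane 10 (not isolated)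
Conditions: 9, 9-BBN, THF, rt; then 8, Pd(dppf)Cl2 (5 mol %), AsPh3, K3PO4 (aq), DMF, rt → 50 °C
Reagents that add atoms: none
Why: B-alkyl Suzuki–Miyaura coupling of the primary alkyl-9-BBN (all B–H consumed beforehand, so the vinyl group is safe) installs the three-carbon C3–C5 chain on C6 without touching any stereocentre.

Step 8
Reactants: 12 (E)-geranylacetone
Product: 14 (5E)-6,10-dimethylundeca-5,9-dien-1-yne, via enol phosphate 13 (not isolated)
Conditions: LiN(iPr)2, THF, −78 °C; ClP(O)(OEt)2; then LiN(iPr)2 (2.2 equiv), −78 °C → rt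
Reagents that add atoms: none
Why: Kinetic methyl-side enolate phosphorylation followed by base-induced elimination converts the methyl ketone into the terminal alkyne without moving the trisubstituted alkenes.

Step 9
Reactants: 14 (5E)-6,10-dimethylundeca-5,9-dien-1-yne
Product: 16 (1E,5E)-1-iodo-2,6,10-trimethylundeca-1,5,9-triene, via alkenylalane 15 (not isolated)
Conditions: AlMe3, Cp2ZrCl2 (25 mol %), CH2Cl2, 0 °C → rt; then I2, THF, −30 → 0 °C
Reagents that add atoms: trimethylaluminium C[Al](C)C; iodine II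
Why: Zirconium-catalysed carboalumination adds methyl and aluminium syn across the alkyne (methyl to the internal carbon), and iodinolysis with retention gives the (E)-alkenyl iodide.

Step 10
Reactants: 11 tert-butyl-[3-[(5S,6S)-6-ethenyl-5,6-dimethyl-5-(triethylsilyloxy)cyclohex-1-en-1-yl]propoxy]dimethylsilane; 16 (1E,5E)-1-iodo-2,6,10-trimethylundeca-1,5,9-triene
Product: 19 (1S,2S,3S,4S)-2-[3-(tert-butyldimethylsilyloxy)propyl]-3,4-dimethyl-4-(triethylsilyloxy)-3-[(3E,7E)-4,8,12-trimethyltrideca-3,7,11-trien-1-yl]cyclohexan-1-ol, via cyclic thexylborane 17 (not isolated), via borinic acid 18 (not isolated)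
Conditions: thexylborane (1.05 equiv), THF, −20 → 20 °C (slow addition of 11); then 16, Pd(dppf)Cl2 (5 mol %), AsPh3, 3 M NaOH, 45 °C; then H2O2, NaOH, 0 °C
Reagents that add atoms: hydrogen peroxide OO
Why: Proposed new method: thexylborane first hydroborates the vinyl group at C13 and its remaining B–H then adds across C6=C7 through a bicyclo[3.3.1] transition state (boron to the less substituted C7, hydrogen to C6 from the face of the C11 arm, which sets the C6 stereocentre); the hydroxide-activated trialkylborane then transfers only its primary alkyl group to the alkenylpalladium iodide with retention of the E geometry, and alkaline peroxide oxidises the remaining C7–B bond; the closest known reactions are the cyclic hydroboration of 1,4- and 1,5-dienes and the B-alkyl Suzuki–Miyaura coupling of primary alkyl groups from dicyclohexyl- or disiamylboranes.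

Step 11
Reactants: 19 (1S,2S,3S,4S)-2-[3-(tert-butyldimethylsilyloxy)propyl]-3,4-dimethyl-4-(triethylsilyloxy)-3-[(3E,7E)-4,8,12-trimethyltrideca-3,7,11-trien-1-yl]cyclohexan-1-ol
Product: 20 (2S,3S,4S)-2-[3-(tert-butyldimethylsilyloxy)propyl]-3,4-dimethyl-4-(triethylsilyloxy)-3-[(3E,7E)-4,8,12-trimethyltrideca-3,7,11-trien-1-yl]cyclohexan-1-one
Conditions: (n-Pr4N)RuO4 (5 mol %), NMO, 4 Å MS, CH2Cl2, rt
Reagents that add atoms: none
Why: Ley–Griffith oxidation of the secondary alcohol is neutral and does not enolise the ketone toward C6, so the new C6 stereocentre and the trisubstituted alkenes survive.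

Step 12
Reactants: 20 (2S,3S,4S)-2-[3-(tert-butyldimethylsilyloxy)propyl]-3,4-dimethyl-4-(triethylsilyloxy)-3-[(3E,7E)-4,8,12-trimethyltrideca-3,7,11-trien-1-yl]cyclohexan-1-one
Product: 21 (4S,5S,6S)-6-[3-(tert-butyldimethylsilyloxy)propyl]-4,5-dimethyl-4-(triethylsilyloxy)-5-[(3E,7E)-4,8,12-trimethyltrideca-3,7,11-trien-1-yl]cyclohex-1-en-1-yl trifluoromethanesulfonate
Conditions: LiN(iPr)2, THF, −78 °C; N-(5-chloropyridin-2-yl)triflimide, −78 °C
Reagents that add atoms: N-(5-chloropyridin-2-yl)-bis(trifluoromethanesulfonimide) Clc1ccc(nc1)N(S(=O)(=O)C(F)(F)F)S(=O)(=O)C(F)(F)F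
Why: Kinetic deprotonation removes a C8 methylene proton, not the hindered tertiary C6–H next to the quaternary carbon, so the enol triflate forms toward C8 and C6 is not epimerised.

Step 13
Reactants: 22 propargyl alcohol
Product: 23 2-(tributylstannyl)prop-2-en-1-ol
Conditions: Bu3SnH, Mo(CO)3(CNtBu)3 (2 mol %), hydroquinone, THF, 55 °C
Reagents that add atoms: tributyltin hydride CCCC[SnH](CCCC)CCCC
Why: Molybdenum-catalysed hydrostannation of propargylic alcohols places tin on the internal carbon, giving the 1,1-disubstituted alkenylstannane.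

Step 14
Reactants: 21 (4S,5S,6S)-6-[3-(tert-butyldimethylsilyloxy)propyl]-4,5-dimethyl-4-(triethylsilyloxy)-5-[(3E,7E)-4,8,12-trimethyltrideca-3,7,11-trien-1-yl]cyclohex-1-en-1-yl trifluoromethanesulfonate; 23 2-(tributylstannyl)prop-2-en-1-ol
Product: 24 2-[(4S,5S,6R)-6-[3-(tert-butyldimethylsilyloxy)propyl]-4,5-dimethyl-4-(triethylsilyloxy)-5-[(3E,7E)-4,8,12-trimethyltrideca-3,7,11-trien-1-yl]cyclohex-1-en-1-yl]prop-2-en-1-ol
Conditions: Pd(PPh3)4 (5 mol %), CuI (10 mol %), LiCl, DMF, 60 °C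
Reagents that add atoms: none
Why: Stille coupling of the enol triflate (chloride- and copper-assisted for the hindered partners) builds the 2,3-disubstituted diene C8=C7–C2(CH2OH)=CH2 and tolerates the free alcohol and silyl ethers.

Step 15
Reactants: 24 2-[(4S,5S,6R)-6-[3-(tert-butyldimethylsilyloxy)propyl]-4,5-dimethyl-4-(triethylsilyloxy)-5-[(3E,7E)-4,8,12-trimethyltrideca-3,7,11-trien-1-yl]cyclohex-1-en-1-yl]prop-2-en-1-ol
Product: 25 (2Z)-2-[(2R,3S,4S)-2-[3-(tert-butyldimethylsilyloxy)propyl]-3,4-dimethyl-4-(triethylsilyloxy)-3-[(3E,7E)-4,8,12-trimethyltrideca-3,7,11-trien-1-yl]cyclohexylidene]propan-1-ol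
Conditions: (naphthalene)Cr(CO)3 (20 mol %), H2 (50 atm), THF, 45 °C
Reagents that add atoms: none
Why: Arene-Cr(CO)3-catalysed 1,4-hydrogenation adds H2 to the two termini (C8 and the exocyclic CH2) of the chromium-bound s-cis diene, so the new methyl is cis to C8 and the CH2OH cis to C6 (Z), while isolated alkenes are inert.

Step 16
Reactants: 25 (2Z)-2-[(2R,3S,4S)-2-[3-(tert-butyldimethylsilyloxy)propyl]-3,4-dimethyl-4-(triethylsilyloxy)-3-[(3E,7E)-4,8,12-trimethyltrideca-3,7,11-trien-1-yl]cyclohexylidene]propan-1-ol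
Product: 26 (2Z)-2-[(2R,3S,4S)-2-[3-(tert-butyldimethylsilyloxy)propyl]-3,4-dimethyl-4-(triethylsilyloxy)-3-[(3E,7E)-4,8,12-trimethyltrideca-3,7,11-trien-1-yl]cyclohexylidene]propanal
Conditions: MnO2 (activated, excess), CH2Cl2, rt, dark
Reagents that add atoms: none
Why: Manganese dioxide oxidises only the allylic alcohol to the enal under neutral conditions that preserve the Z geometry and both silyl ethers.

Step 17
Reactants: 26 (2Z)-2-[(2R,3S,4S)-2-[3-(tert-butyldimethylsilyloxy)propyl]-3,4-dimethyl-4-(triethylsilyloxy)-3-[(3E,7E)-4,8,12-trimethyltrideca-3,7,11-trien-1-yl]cyclohexylidene]propanal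
Product: 27 iridal
Conditions: HF·pyridine, pyridine, THF, 0 °C → rt
Reagents that add atoms: none
Why: Buffered fluoride desilylation removes the primary TBS and tertiary TES ethers without touching the enal, the alkenes or any stereocentre.

**Compound list**
1 | 2,3-dimethylcyclohex-2-en-1-one | CC1=C(C)C(=O)CCC1 | starting material
2 | (R)-2,3-dimethylcyclohex-2-en-1-ol | O[C@@H]1CCCC(C)=C1C | intermediate
3 | (1R,2R,6S)-1,6-dimethyl-7-oxabicyclo[4.1.0]heptan-2-ol | O[C@@H]1CCC[C@]2(C)O[C@]12C | intermediate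
4 | (1S,6S)-1,6-dimethyl-7-oxabicyclo[4.1.0]heptan-2-one | O=C1CCC[C@]2(C)O[C@]12C | intermediate
5 | (1R,2S,6S)-2-ethenyl-1,6-dimethyl-7-oxabicyclo[4.1.0]heptan-2-ol | C=C[C@@]1(O)CCC[C@]2(C)O[C@]12C | intermediate
6 | (2R,3S)-2-ethenyl-3-hydroxy-2,3-dimethylcyclohexan-1-one | C=C[C@@]1(C)C(=O)CCC[C@]1(C)O | intermediate (not isolated)
7 | (2R,3S)-2-ethenyl-2,3-dimethyl-3-(triethylsilyloxy)cyclohexan-1-one | C=C[C@@]1(C)C(=O)CCC[C@]1(C)O[Si](CC)(CC)CC | intermediate
8 | (5S,6R)-6-ethenyl-5,6-dimethyl-5-(triethylsilyloxy)cyclohex-1-en-1-yl trifluoromethanesulfonate | C=C[C@@]1(C)C(OS(=O)(=O)C(F)(F)F)=CCC[C@]1(C)O[Si](CC)(CC)CC | intermediate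
9 | allyl tert-butyldimethylsilyl ether | C=CCO[Si](C)(C)C(C)(C)C | starting material
10 | 9-[3-(tert-butyldimethylsilyloxy)propyl]-9-borabicyclo[3.3.1]nonane | CC(C)(C)[Si](C)(C)OCCCB1C2CCCC1CCC2 | intermediate (not isolated)
11 | tert-butyl-[3-[(5S,6S)-6-ethenyl-5,6-dimethyl-5-(triethylsilyloxy)cyclohex-1-en-1-yl]propoxy]dimethylsilane | C=C[C@@]1(C)C(CCCO[Si](C)(C)C(C)(C)C)=CCC[C@]1(C)O[Si](CC)(CC)CC | intermediate
12 | (E)-geranylacetone, (5E)-6,10-dimethylundeca-5,9-dien-2-one | CC(=O)CC/C=C(\C)CCC=C(C)C | starting material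
13 | diethyl (5E)-6,10-dimethylundeca-1,5,9-trien-2-yl phosphate | C=C(CC/C=C(\C)CCC=C(C)C)OP(=O)(OCC)OCC | intermediate (not isolated)
14 | (5E)-6,10-dimethylundeca-5,9-dien-1-yne | C#CCC/C=C(\C)CCC=C(C)C | intermediate
15 | dimethyl[(1E,5E)-2,6,10-trimethylundeca-1,5,9-trien-1-yl]alane | C[Al](C)/C=C(\C)CC/C=C(\C)CCC=C(C)C | intermediate (not isolated)
16 | (1E,5E)-1-iodo-2,6,10-trimethylundeca-1,5,9-triene | I/C=C(\C)CC/C=C(\C)CCC=C(C)C | intermediate
17 | cyclic thexylborane: 2-(2,3-dimethylbutan-2-yl)-2-borabicyclo[3.3.1]nonane core in which boron bridges C13 and ring C7 on the face of the former vinyl group; C6–H on the same face; 5,6-dimethyl, 6-triethylsilyloxy, 9-[3-(tert-butyldimethylsilyloxy)propyl] | CC(C)C(C)(C)B1CC[C@@]2(C)[C@H](CCCO[Si](C)(C)C(C)(C)C)[C@@H]1CC[C@]2(C)O[Si](CC)(CC)CC | intermediate (not isolated)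
18 | borinic acid: coupled product carrying B(OH)(2,3-dimethylbutan-2-yl) on ring C7, cis to the homofarnesyl chain | CC(C)=CCC/C(C)=C/CC/C(C)=C/CC[C@@]1(C)[C@H](CCCO[Si](C)(C)C(C)(C)C)[C@@H](B(O)C(C)(C)C(C)C)CC[C@]1(C)O[Si](CC)(CC)CC | intermediate (not isolated)
19 | (1S,2S,3S,4S)-2-[3-(tert-butyldimethylsilyloxy)propyl]-3,4-dimethyl-4-(triethylsilyloxy)-3-[(3E,7E)-4,8,12-trimethyltrideca-3,7,11-trien-1-yl]cyclohexan-1-ol | CC(C)=CCC/C(C)=C/CC/C(C)=C/CC[C@@]1(C)[C@H](CCCO[Si](C)(C)C(C)(C)C)[C@@H](O)CC[C@]1(C)O[Si](CC)(CC)CC | intermediate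
20 | (2S,3S,4S)-2-[3-(tert-butyldimethylsilyloxy)propyl]-3,4-dimethyl-4-(triethylsilyloxy)-3-[(3E,7E)-4,8,12-trimethyltrideca-3,7,11-trien-1-yl]cyclohexan-1-one | CC(C)=CCC/C(C)=C/CC/C(C)=C/CC[C@@]1(C)[C@H](CCCO[Si](C)(C)C(C)(C)C)C(=O)CC[C@]1(C)O[Si](CC)(CC)CC | intermediate
21 | (4S,5S,6S)-6-[3-(tert-butyldimethylsilyloxy)propyl]-4,5-dimethyl-4-(triethylsilyloxy)-5-[(3E,7E)-4,8,12-trimethyltrideca-3,7,11-trien-1-yl]cyclohex-1-en-1-yl trifluoromethanesulfonate | CC(C)=CCC/C(C)=C/CC/C(C)=C/CC[C@@]1(C)[C@H](CCCO[Si](C)(C)C(C)(C)C)C(OS(=O)(=O)C(F)(F)F)=CC[C@]1(C)O[Si](CC)(CC)CC | intermediate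
22 | propargyl alcohol | C#CCO | starting material
23 | 2-(tributylstannyl)prop-2-en-1-ol | C=C(CO)[Sn](CCCC)(CCCC)CCCC | intermediate
24 | 2-[(4S,5S,6R)-6-[3-(tert-butyldimethylsilyloxy)propyl]-4,5-dimethyl-4-(triethylsilyloxy)-5-[(3E,7E)-4,8,12-trimethyltrideca-3,7,11-trien-1-yl]cyclohex-1-en-1-yl]prop-2-en-1-ol | CC(C)=CCC/C(C)=C/CC/C(C)=C/CC[C@@]1(C)[C@H](CCCO[Si](C)(C)C(C)(C)C)C(C(=C)CO)=CC[C@]1(C)O[Si](CC)(CC)CC | intermediate
25 | (2Z)-2-[(2R,3S,4S)-2-[3-(tert-butyldimethylsilyloxy)propyl]-3,4-dimethyl-4-(triethylsilyloxy)-3-[(3E,7E)-4,8,12-trimethyltrideca-3,7,11-trien-1-yl]cyclohexylidene]propan-1-ol | CC(C)=CCC/C(C)=C/CC/C(C)=C/CC[C@@]1(C)[C@H](CCCO[Si](C)(C)C(C)(C)C)/C(=C(/C)CO)CC[C@]1(C)O[Si](CC)(CC)CC | intermediate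
26 | (2Z)-2-[(2R,3S,4S)-2-[3-(tert-butyldimethylsilyloxy)propyl]-3,4-dimethyl-4-(triethylsilyloxy)-3-[(3E,7E)-4,8,12-trimethyltrideca-3,7,11-trien-1-yl]cyclohexylidene]propanal | CC(C)=CCC/C(C)=C/CC/C(C)=C/CC[C@@]1(C)[C@H](CCCO[Si](C)(C)C(C)(C)C)/C(=C(/C)C=O)CC[C@]1(C)O[Si](CC)(CC)CC | intermediate
27 | iridal, (2Z)-2-[(2R,3S,4S)-4-hydroxy-2-(3-hydroxypropyl)-3,4-dimethyl-3-[(3E,7E)-4,8,12-trimethyltrideca-3,7,11-trien-1-yl]cyclohexylidene]propanal | CC(C)=CCC/C(C)=C/CC/C(C)=C/CC[C@@]1(C)[C@H](CCCO)/C(=C(/C)C=O)CC[C@]1(C)O | target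

**Step count and risks**

Total steps: 17. Longest linear sequence: 14 (steps 1–7, 10–12, 14–17).

Risk 1, step 10 (cyclic hydroboration / alkyl transfer in one flask). The bridged trialkylborane 17 is hindered, so ate-complex formation and transfer of the primary alkyl group to palladium may be slow, and intermolecular hydroboration can compete if 11 is not added slowly. Fallback, setting out from 11 and coming back at 20: run the same thexylborane cyclic hydroboration but oxidise directly (NaOH, H2O2) to (1S,2S,3S,4S)-2-[3-(tert-butyldimethylsilyloxy)propyl]-3-(2-hydroxyethyl)-3,4-dimethyl-4-(triethylsilyloxy)cyclohexan-1-ol F1. Convert its primary alcohol selectively (I2, PPh3, imidazole) into (1S,2S,3S,4S)-2-[3-(tert-butyldimethylsilyloxy)propyl]-3-(2-iodoethyl)-3,4-dimethyl-4-(triethylsilyloxy)cyclohexan-1-ol F2, and oxidise ((n-Pr4N)RuO4, NMO) to (2S,3S,4S)-2-[3-(tert-butyldimethylsilyloxy)propyl]-3-(2-iodoethyl)-3,4-dimethyl-4-(triethylsilyloxy)cyclohexan-1-one F3. Zinc dust/LiCl in THF then gives iodo[2-[(1S,2S,6S)-2-[3-(tert-butyldimethylsilyloxy)propyl]-1,6-dimethyl-3-oxo-6-(triethylsilyloxy)cyclohexyl]ethyl]zinc F4, and Negishi coupling of this ketone-tolerant alkylzinc with 16 (Pd(dppf)Cl2, THF, 40 °C) gives 20.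

Risk 2, step 15 (chromium-catalysed 1,4-hydrogenation). The 2,3-disubstituted diene must reach the s-cis chromium-bound form next to the axial C6 chain; slow turnover or chromium-induced hydrogen shifts would erode yield. Fallback, setting out from 20 and coming back at 25: Peterson olefination of 20 with the lithium enolate of ethyl 2-(trimethylsilyl)propanoate (LiN(iPr)2, THF, −78 °C → rt) gives ethyl (2Z)-2-[(2R,3S,4S)-2-[3-(tert-butyldimethylsilyloxy)propyl]-3,4-dimethyl-4-(triethylsilyloxy)-3-[(3E,7E)-4,8,12-trimethyltrideca-3,7,11-trien-1-yl]cyclohexylidene]propanoate F5 together with its geometric isomer, the corresponding ethyl (2E)-cyclohexylidenepropanoate F6. The two are separated by chromatography, F6 is recycled by sensitised photoisomerisation, and i-Bu2AlH reduction of F5 (CH2Cl2, −78 °C) gives 25. This gives up stereospecificity for a separable mixture.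

Risk 3, step 5 (semipinacol). Both epoxide carbons are tertiary, so Lewis-acid ionisation at C10 (methyl shift or ring contraction) can compete with the vinyl-assisted opening at C11. Fallback, setting out from 4 and coming back at 6: add [1-(trimethylsilyl)vinyl]magnesium bromide/CeCl3 to 4 to give (1R,2R,6S)-1,6-dimethyl-2-[1-(trimethylsilyl)ethenyl]-7-oxabicyclo[4.1.0]heptan-2-ol F7. Its migrating group is strongly accelerated because the developing charge sits β to silicon, so BF3·OEt2 at −78 °C should give (2R,3S)-3-hydroxy-2,3-dimethyl-2-[1-(trimethylsilyl)ethenyl]cyclohexan-1-one F8 by opening at C11 only. Ipso-protodesilylation (CF3CO2H, CH2Cl2, 0 °C) then gives 6, which is silylated as in step 5 to 7.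

**Further compounds**
F1 | step 10 | (1S,2S,3S,4S)-2-[3-(tert-butyldimethylsilyloxy)propyl]-3-(2-hydroxyethyl)-3,4-dimethyl-4-(triethylsilyloxy)cyclohexan-1-ol | OCC[C@@]1(C)[C@H](CCCO[Si](C)(C)C(C)(C)C)[C@@H](O)CC[C@]1(C)O[Si](CC)(CC)CC
F2 | step 10 | (1S,2S,3S,4S)-2-[3-(tert-butyldimethylsilyloxy)propyl]-3-(2-iodoethyl)-3,4-dimethyl-4-(triethylsilyloxy)cyclohexan-1-ol | ICC[C@@]1(C)[C@H](CCCO[Si](C)(C)C(C)(C)C)[C@@H](O)CC[C@]1(C)O[Si](CC)(CC)CC
F3 | step 10 | (2S,3S,4S)-2-[3-(tert-butyldimethylsilyloxy)propyl]-3-(2-iodoethyl)-3,4-dimethyl-4-(triethylsilyloxy)cyclohexan-1-one | ICC[C@@]1(C)[C@H](CCCO[Si](C)(C)C(C)(C)C)C(=O)CC[C@]1(C)O[Si](CC)(CC)CC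
F4 | step 10 | iodo[2-[(1S,2S,6S)-2-[3-(tert-butyldimethylsilyloxy)propyl]-1,6-dimethyl-3-oxo-6-(triethylsilyloxy)cyclohexyl]ethyl]zinc | I[Zn]CC[C@@]1(C)[C@H](CCCO[Si](C)(C)C(C)(C)C)C(=O)CC[C@]1(C)O[Si](CC)(CC)CC
F5 | step 15 | ethyl (2Z)-2-[(2R,3S,4S)-2-[3-(tert-butyldimethylsilyloxy)propyl]-3,4-dimethyl-4-(triethylsilyloxy)-3-[(3E,7E)-4,8,12-trimethyltrideca-3,7,11-trien-1-yl]cyclohexylidene]propanoate | CC(C)=CCC/C(C)=C/CC/C(C)=C/CC[C@@]1(C)[C@H](CCCO[Si](C)(C)C(C)(C)C)/C(=C(/C)C(=O)OCC)CC[C@]1(C)O[Si](CC)(CC)CC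
F6 | step 15 | ethyl (2E)-2-[(2R,3S,4S)-2-[3-(tert-butyldimethylsilyloxy)propyl]-3,4-dimethyl-4-(triethylsilyloxy)-3-[(3E,7E)-4,8,12-trimethyltrideca-3,7,11-trien-1-yl]cyclohexylidene]propanoate | CC(C)=CCC/C(C)=C/CC/C(C)=C/CC[C@@]1(C)[C@H](CCCO[Si](C)(C)C(C)(C)C)/C(=C(\C)C(=O)OCC)CC[C@]1(C)O[Si](CC)(CC)CC
F7 | step 5 | (1R,2R,6S)-1,6-dimethyl-2-[1-(trimethylsilyl)ethenyl]-7-oxabicyclo[4.1.0]heptan-2-ol | C=C([Si](C)(C)C)[C@@]1(O)CCC[C@]2(C)O[C@]12C
F8 | step 5 | (2R,3S)-3-hydroxy-2,3-dimethyl-2-[1-(trimethylsilyl)ethenyl]cyclohexan-1-one | C=C([Si](C)(C)C)[C@@]1(C)C(=O)CCC[C@]1(C)O
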